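## Analysis of the target

Target 21 is a cis-fused decalin of the eremophilane type. The numbering used throughout is: ring A = C1–C2–C3–C4–C5–C10 (ketone at C2, CH3-15 on C4); ring B = C5–C6–C7–C8–C9–C10 (isopropenyl C11–C13 on C7, acetate on O8, 3-methylbut-2-enoate on O9); CH3-14 sits on the quaternary ring-fusion carbon C5. Six contiguous stereocentres are present (4S,5R,7R,8R,9S,10S). CH3-15, CH3-14, H-10 and the isopropenyl group lie on one face (called β below) and both ester oxygens on the other (α). The methyl groups are therefore cis, the ring fusion is cis, O8 and O9 are cis, and C7/C8 are trans. Sensitive points are the two different esters on a cis-diol (acyl migration), the senecioate (base-induced deconjugation) and the isopropenyl group, which rules out unselective hydrogenation or hydroboration. The difficulty lies in the quaternary C5 flanked by C4 and C10, in five stereocentres around ring B, and in telling O8 from O9. The strategy rests on C5–C10 being cis with an oxygen on C9 beside C10: ring B is the cyclohexene retron C5–C6–C7=C8–C9–C10 of a ring A enone (C5=C10, carbonyl at C1) and a 1-oxygenated butadiene C6–C9. The C7=C8 alkene left beside the C9 oxygen is the handle for C7 and C8; the price is that the carbonyl must later move from C1 to C2, and while it sits on C1 the C9 oxygen is β to it and C10 can epimerise.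

## Retrosynthetic reasoning

21 is first cut at the two ester C–O bonds. The hindered axial O9 ester goes on last (21 from hydroxy acetate 20) and the acetate on the equatorial 8-OH before it (20 from diol ketone 19). This order uses the intrinsic reactivity difference of the two hydroxyls and keeps the base-sensitive senecioate out of all earlier steps.

The C2 carbonyl of 19 is traced to a C1 carbonyl, because only a C1 ketone makes ring A a dienophile for C5=C10. The shift is a 1,2-carbonyl transposition through vinyl sulfide 17 (hydrolysed to 19 via acetonide ketone 18). 17 comes from tosylhydrazone 15 of ketone 14 by lithiation at C2, sulfenylation (16) and loss of nitrogen. This version never enolises towards C10 and creates no new stereocentre.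

Ketone 14 is traced through alcohol 13 to triol 12. The cis-8,9-diol is masked as its acetonide so that only O1 is oxidised; the acetonide also withstands the organolithium step.

In 12 the C7–C11 bond is cut. The isopropenyl group is trans to O8, which is the signature of an SN2 opening of the 7α,8α-epoxide 11 by an isopropenyl nucleophile at C7. The forward step must choose C7 over C8 and attack from the β-face.

Epoxide 11 comes from allylic alcohol 10 by oxygen delivery directed by the 9α-hydroxyl. Diol 10 comes from adduct 9 by hydride, which removes the labile β-acetoxy ketone in the same operation.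

Adduct 9 is cut at C5–C6 and C9–C10, the key disconnection, into enone 7 and diene 8. It is made there because these two bonds create the quaternary C5, the cis fusion and the C9 oxygen in one convergent step from two small fragments. The forward reaction has to overcome the low reactivity of a β,β-disubstituted enone and must be face-, endo- and ortho-selective.

Enone 7 carries the only stereocentre not derived by substrate control. It is traced to silyl enol ether 6 (dehydrogenation) and to enone 5 (conjugate methyl addition). 5 comes from keto aldehyde 3 by aldol condensation through 4, and 3 from aldehyde 1 and enone 2 by a catalytic asymmetric Michael addition that sets C4.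

## Alternatives that were turned down

Alternative 1: Both rings are disconnected at once at C5–C10 and C6–C7. In the open-chain precursor, the C5=C6 alkene (activated by a C14 aldehyde on C5) would add across a (7E,9Z)-diene C7=C8–C9=C10, thermally or with a Lewis acid, to give A1 (cis-fused 14-oxoeremophila-8,11-diene 2-ethylene ketal).
- For: two rings, the quaternary C5 and the C7 centre arise in one step; an enal is a much better dienophile than a β,β-disubstituted enone; the C2 oxygen is in place from the start. On these points it is stronger than the chosen route.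
- Against: a (Z)-diene terminus reaches the s-cis form reluctantly and can undergo a 1,5-hydrogen shift; fusion and the C4/C5 relation hang on one tether stereocentre; the C14 aldehyde must be reduced to CH3 past two alkenes; O8 and O9 must be added to C8=C9 from the concave α-face in competition with the isopropenyl group; the geometry-defined polyene aldehyde is itself a long linear synthesis.
- Comparison: the chosen route uses two short fragments, sets the C9 oxygen in the cycloaddition and uses it to steer C7 and C8, and pays with the C1-to-C2 shift.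

Alternative 2: Ring B is closed on ring A at C5–C6 by a [3,3] shift of a bridged carbinol from a masked o-benzoquinone cycloadduct. The potassium alkoxide at C8 of that precursor would rearrange (anionic oxy-Cope), C3–C8 breaking and C5–C6 forming, and C7 protonation of the enolate gives A2 (cis-fused 9,9-dimethoxy-2-silyloxyeremophila-3,11-dien-8-one).
- For: a sigmatropic shift forms the hindered C5 centre more surely than an intermolecular cycloaddition; oxygen arrives on C2, C8 and C9 with the isopropenyl group already present. On functional-group placement it is stronger.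
- Against: A2 has a C3=C4 alkene, so C4 must be set by hydrogenating a trisubstituted alkene beside the more reactive isopropenyl group; C7 depends on an enolate protonation; C8 and C9 need two separate face-selective reductions and must then be told apart; the bridged precursor is racemic unless its cycloaddition is made asymmetric.
- Comparison: the chosen route carries C4 from a catalytic asymmetric step, derives every other centre from it, and needs no chemoselective hydrogenation.

Alternative 3: C5–C10 is disconnected across a ten-membered ring. Hydrogen-atom transfer from an iron hydride to C6 of the C5=C6 alkene of the ring precursor would give a tertiary C5 radical that adds transannularly to C10 of an enedione, closing both rings to A3 (cis-fused 4,5-dimethyldecalin-2,9-dione).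
- For: radical conjugate addition tolerates the crowded quaternary centre; the C2 and C9 carbonyls are at the right carbons, so no transposition is needed. On ring A oxidation pattern it is stronger.
- Against: the medium ring with a defined trisubstituted alkene must be built first; fusion and the C4/C5 relation depend on the ring conformation at the moment of cyclisation; A3 has nothing on C7 or C8, so isopropenyl and O8 would need desaturation, conjugate addition, α-hydroxylation and reduction at the C9 ketone with the C2 ketone masked.
- Comparison: the chosen cycloaddition leaves C7=C8 exactly beside the C9 oxygen, where the remaining groups are needed, and starts from much simpler material.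

Key step: step 5

## Route

Remarks on the chemistry:
- α/β: β is the face of the decalin carrying CH3-14, CH3-15 and H-10; α is the opposite face. Bicyclic compounds are numbered as the target.
- Commercial 1-acetoxybuta-1,3-diene is an E/Z mixture. It is used in excess, and only the (E) isomer 8 is expected to react, since the (Z) isomer reaches the s-cis form with difficulty.
- C1 of 10–13 (and C3 of 4, C2 of 16) forms without control and is removed again; these centres are written 1ξ and carry no descriptor in the SMILES.

Step 1
Reactants: 1 propanal; 2 but-3-en-2-one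
Product: 3 (S)-2-methyl-5-oxohexanal
Conditions: (R)-2-(methoxydiphenylmethyl)pyrrolidine (5 mol %), ethyl 3,4-dihydroxybenzoate (20 mol %), neat, 4 °C
Reagents that add atoms: none
Why: Enamine-catalysed Michael addition; the diarylmethyl group of the (R)-catalyst shields one face of the (E)-enamine of 1, so 2 (hydrogen-bonded to the catechol) bonds to the open face and C2 should be set as S.

Step 2
Reactants: 3 (S)-2-methyl-5-oxohexanal
Product: 5 (S)-4-methylcyclohex-2-en-1-one, via 3-hydroxy-4-methylcyclohexanone 4 (not isolated)
Conditions: LiOH (0.1 equiv), i-PrOH, rt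
Reagents that add atoms: none
Why: Intramolecular aldol condensation of the methyl ketone onto the aldehyde; once the ring has closed the stereocentre is the γ-carbon of the enone and no longer acidic, and mild base with short contact limits enolisation of the aldehyde beforehand.

Step 3
Reactants: 5 (S)-4-methylcyclohex-2-en-1-one
Product: 6 trimethyl{[(3R,4S)-3,4-dimethylcyclohex-1-en-1-yl]oxy}silane
Conditions: Me2CuLi (from MeLi, CuI), Me3SiCl, Et2O/THF, −78 °C; Et3N, aq. NaHCO3
Reagents that add atoms: lithium dimethylcuprate, [Li+].C[Cu-]C; chlorotrimethylsilane, C[Si](C)(C)Cl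
Why: Gilman cuprate 1,4-addition with silyl trapping of the enolate; methyl enters C3 anti to the C4 methyl, a centre that is flattened again in step 4.

Step 4
Reactants: 6 trimethyl{[(3R,4S)-3,4-dimethylcyclohex-1-en-1-yl]oxy}silane
Product: 7 (S)-3,4-dimethylcyclohex-2-en-1-one
Conditions: Pd(OAc)2 (1.05 equiv), MeCN, rt
Reagents that add atoms: none
Why: Saegusa–Ito oxidation; the palladium enolate loses its only β-hydrogen (C3–H), restoring the C2=C3 alkene with the new methyl on it and releasing zerovalent palladium; C4 is not touched.

Step 5
Reactants: 7 (S)-3,4-dimethylcyclohex-2-en-1-one; 8 (E)-1-acetoxybuta-1,3-diene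
Product: 9 (1R,4aR,5S,8aS)-4a,5-dimethyl-8-oxo-1,4,4a,5,6,7,8,8a-octahydronaphthalen-1-yl acetate (route numbering: 9α-acetoxy-4β,5β-dimethyl-10βH-decal-7-en-1-one)
Conditions: 7 precomplexed with AlBr3/AlMe3 (10:1, 1.2 equiv), toluene/CH2Cl2, −20 °C; then 8 (3 equiv), −20 to 0 °C
Reagents that add atoms: none
Why: AlBr3 (AlMe3 scavenges protic acid) binds the carbonyl of 7 and lowers its LUMO, and 8 adds in a concerted but asynchronous [4+2] in which the unsubstituted diene terminus C6 bonds first to the β-carbon C5 and the acetoxy-bearing C9 then closes onto the α-carbon C10. The closest known reaction type is the Lewis-acid-promoted Diels–Alder reaction of 3-alkylcyclohex-2-enones with butadienes, which gives cis-fused angular-methyl decalones and needs strong aluminium Lewis acids for β,β-disubstituted enones. Ring B is the only ring closed, as a cyclohexene by suprafacial–suprafacial cycloaddition onto the pre-formed ring A. At C5 and C10, addition to the ring cis-alkene forces CH3-14 and H-10 cis, hence the cis fusion. For face selectivity, allylic strain with the methyl on the alkene carbon C5 holds CH3-15 pseudoaxial, so the diene should come in anti to it and CH3-14 should end cis to CH3-15. At C9, the endo transition state, with the diene under the complexed C1 carbonyl, places the acetoxy group cis to C1 (9α). Ortho regiochemistry follows from the donor at the diene terminus, which makes C6 the nucleophilic end and matches it with the electrophilic β-carbon. The step thus needs face, endo and ortho selectivity at once, each resting on a feature already present in 7 or 8, and it leaves C4 untouched.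

Step 6
Reactants: 9 9α-acetoxy-4β,5β-dimethyl-10βH-decal-7-en-1-one
Product: 10 4β,5β-dimethyl-10βH-decal-7-ene-1ξ,9α-diol
Conditions: LiAlH4, THF, −78 to 0 °C; aq. NaOH work-up
Reagents that add atoms: none
Why: Hydride reduction of the ketone and reductive cleavage of the acetate in one operation; removing the C1 carbonyl at once excludes β-elimination of the C9 oxygen and epimerisation at C10, and the C1 configuration is immaterial.

Step 7
Reactants: 10 4β,5β-dimethyl-10βH-decal-7-ene-1ξ,9α-diol
Product: 11 7α,8α-epoxy-4β,5β-dimethyl-10βH-decalin-1ξ,9α-diol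
Conditions: VO(acac)2 (5 mol %), t-BuOOH, CH2Cl2, 0 °C to rt
Reagents that add atoms: tert-butyl hydroperoxide, CC(C)(C)OO
Why: Hydroxyl-directed epoxidation of a cyclic allylic alcohol; the vanadium peroxide bound to the 9α-oxygen should deliver oxygen to the α-face of C7=C8, which fixes C8 and prepares C7 for inversion.

Step 8
Reactants: 11 7α,8α-epoxy-4β,5β-dimethyl-10βH-decalin-1ξ,9α-diol
Product: 12 7β-isopropenyl-4β,5β-dimethyl-10βH-decalin-1ξ,8α,9α-triol
Conditions: CH2=C(CH3)MgBr (5 equiv), CuI (20 mol %), THF, −30 to 0 °C
Reagents that add atoms: 2-propenylmagnesium bromide, C=C(C)[Mg]Br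
Why: Copper-catalysed Grignard opening of an epoxide by SN2 attack with inversion; C7 is the carbon remote from the C9 alkoxide (C8 is deactivated inductively and shielded), and trans-diaxial (Fürst–Plattner) opening from the β-face should give 7β-isopropenyl with O8 left α.

Step 9
Reactants: 12 7β-isopropenyl-4β,5β-dimethyl-10βH-decalin-1ξ,8α,9α-triol
Product: 13 8α,9α-isopropylidenedioxy-7β-isopropenyl-4β,5β-dimethyl-10βH-decalin-1ξ-ol
Conditions: Me2C(OMe)2, PPTS (cat.), acetone, rt
Reagents that add atoms: 2,2-dimethoxypropane, COC(C)(C)OC
Why: Acetonide formation; the cis-8,9-diol closes the favoured five-membered dioxolane, so only O1 stays free, and the group tolerates the organolithium chemistry of step 12.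

Step 10
Reactants: 13 8α,9α-isopropylidenedioxy-7β-isopropenyl-4β,5β-dimethyl-10βH-decalin-1ξ-ol
Product: 14 8α,9α-isopropylidenedioxy-7β-isopropenyl-4β,5β-dimethyl-10βH-decalin-1-one
Conditions: Dess–Martin periodinane, NaHCO3, CH2Cl2, 0 °C to rt
Reagents that add atoms: none
Why: Mild buffered oxidation of the secondary alcohol merges the C1 epimers into one ketone without epimerising C10 or eliminating the β-oxygen at C9.

Step 11
Reactants: 14 8α,9α-isopropylidenedioxy-7β-isopropenyl-4β,5β-dimethyl-10βH-decalin-1-one
Product: 15 (E)-p-toluenesulfonylhydrazone of 14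
Conditions: TsNHNH2, EtOH, 40 °C
Reagents that add atoms: p-toluenesulfonyl hydrazide, Cc1ccc(cc1)S(=O)(=O)NN
Why: Hydrazone formation; the N–NHTs group should point to the less hindered C2 side, which fixes the site of the syn-directed lithiation in step 12.

Step 12
Reactants: 15 (E)-p-toluenesulfonylhydrazone of 14
Product: 17 8α,9α-isopropylidenedioxy-7β-isopropenyl-4β,5β-dimethyl-2-(methylsulfanyl)-10βH-decal-1-ene, via 2-methylsulfanyl tosylhydrazone 16 (not isolated)
Conditions: n-BuLi (2.2 equiv), TMEDA, THF, −78 to −20 °C; MeSSMe, −78 °C; n-BuLi (1.5 equiv), −78 °C to rt; H2O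
Reagents that add atoms: dimethyl disulfide, CSSC
Why: Shapiro reaction with sulfenylation of the hydrazone dianion (a 1,2-carbonyl transposition): lithiation at C2, C–S bond formation, second lithiation of the now more acidic C2–H, loss of sulfinate and nitrogen to the C1 vinyllithium, and protonation. The C1=C2 vinyl sulfide forms regiospecifically and C10 is never deprotonated.

Step 13
Reactants: 17 8α,9α-isopropylidenedioxy-7β-isopropenyl-4β,5β-dimethyl-2-(methylsulfanyl)-10βH-decal-1-ene
Product: 19 8α,9α-dihydroxy-7β-isopropenyl-4β,5β-dimethyl-10βH-decalin-2-one, via acetonide ketone 18 (not isolated)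
Conditions: HgCl2 (2 equiv), MeCN/H2O (4:1), 50 °C; then 1 M HCl, THF, rt
Reagents that add atoms: water, O
Why: Thiophilic mercury-assisted hydrolysis of the vinyl sulfide places the carbonyl on C2, and aqueous acid then cleaves the dioxolane; C10 is now β to the ketone and configurationally safe.

Step 14
Reactants: 19 8α,9α-dihydroxy-7β-isopropenyl-4β,5β-dimethyl-10βH-decalin-2-one
Product: 20 8α-acetoxy-9α-hydroxy-7β-isopropenyl-4β,5β-dimethyl-10βH-decalin-2-one
Conditions: AcCl (1.1 equiv), 2,4,6-collidine, CH2Cl2, −78 °C
Reagents that add atoms: acetyl chloride, CC(=O)Cl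
Why: Kinetic acylation of the less hindered, equatorial 8-OH; the 9-OH is axial and flanked by the ring fusion, so it should react much more slowly.

Step 15
Reactants: 20 8α-acetoxy-9α-hydroxy-7β-isopropenyl-4β,5β-dimethyl-10βH-decalin-2-one
Product: 21 (4S,5R,7R,8R,9S,10S)-8α-acetoxy-9α-(3-methylbut-2-enoyloxy)-10βH-eremophil-11-en-2-one
Conditions: 3-methylbut-2-enoyl chloride, DMAP, pyridine, CH2Cl2, 0 °C to rt
Reagents that add atoms: 3-methylbut-2-enoyl chloride, CC(C)=CC(=O)Cl
Why: DMAP-catalysed acylation of the remaining hindered alcohol; pyridine in place of a trialkylamine limits vinylketene formation and so keeps the ester conjugated.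

## Compound list

1 | propanal | CCC=O | starting material
2 | but-3-en-2-one (methyl vinyl ketone) | CC(=O)C=C | starting material
3 | (S)-2-methyl-5-oxohexanal | O=C[C@@H](C)CCC(C)=O | intermediate
4 | (4S)-3-hydroxy-4-methylcyclohexan-1-one (C3 epimers) | C[C@H]1CCC(=O)CC1O | intermediate (not isolated)
5 | (S)-4-methylcyclohex-2-en-1-one | C[C@H]1CCC(=O)C=C1 | intermediate
6 | trimethyl{[(3R,4S)-3,4-dimethylcyclohex-1-en-1-yl]oxy}silane | C[C@H]1CCC(O[Si](C)(C)C)=C[C@@H]1C | intermediate
7 | (S)-3,4-dimethylcyclohex-2-en-1-one | C[C@H]1CCC(=O)C=C1C | intermediate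
8 | (E)-1-acetoxybuta-1,3-diene | CC(=O)O/C=C/C=C | starting material
9 | (1R,4aR,5S,8aS)-4a,5-dimethyl-8-oxo-1,4,4a,5,6,7,8,8a-octahydronaphthalen-1-yl acetate (9α-acetoxy-4β,5β-dimethyl-10βH-decal-7-en-1-one) | C1[C@@]2(C)[C@H](C(=O)CC[C@@H]2C)[C@H](OC(C)=O)C=C1 | intermediate
10 | 4β,5β-dimethyl-10βH-decal-7-ene-1ξ,9α-diol | C[C@H]1CCC(O)[C@H]2[C@]1(C)CC=C[C@H]2O | intermediate
11 | 7α,8α-epoxy-4β,5β-dimethyl-10βH-decalin-1ξ,9α-diol | C[C@H]1CCC(O)[C@H]2[C@]1(C)C[C@H]3O[C@H]3[C@H]2O | intermediate
12 | 7β-isopropenyl-4β,5β-dimethyl-10βH-decalin-1ξ,8α,9α-triol | C=C(C)[C@H]1C[C@@]2(C)[C@H](C(O)CC[C@@H]2C)[C@H](O)[C@@H]1O | intermediate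
13 | 8α,9α-isopropylidenedioxy-7β-isopropenyl-4β,5β-dimethyl-10βH-decalin-1ξ-ol | C=C(C)[C@H]1C[C@@]2(C)[C@H](C(O)CC[C@@H]2C)[C@@H]3OC(C)(C)O[C@H]13 | intermediate
14 | 8α,9α-isopropylidenedioxy-7β-isopropenyl-4β,5β-dimethyl-10βH-decalin-1-one | C=C(C)[C@H]1C[C@@]2(C)[C@H](C(=O)CC[C@@H]2C)[C@@H]3OC(C)(C)O[C@H]13 | intermediate
15 | (E)-p-toluenesulfonylhydrazone of 14 (NHTs on the C2 side) | C=C(C)[C@H]1C[C@@]2(C)[C@H](/C(=N/NS(=O)(=O)c4ccc(C)cc4)CC[C@@H]2C)[C@@H]3OC(C)(C)O[C@H]13 | intermediate
16 | 2ξ-methylsulfanyl derivative of 15 (present as its N-lithio salt) | C=C(C)[C@H]1C[C@@]2(C)[C@H](C(=NNS(=O)(=O)c4ccc(C)cc4)C(SC)C[C@@H]2C)[C@@H]3OC(C)(C)O[C@H]13 | intermediate (not isolated)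
17 | 8α,9α-isopropylidenedioxy-7β-isopropenyl-4β,5β-dimethyl-2-(methylsulfanyl)-10βH-decal-1-ene | C=C(C)[C@H]1C[C@@]2(C)[C@H](C=C(SC)C[C@@H]2C)[C@@H]3OC(C)(C)O[C@H]13 | intermediate
18 | 8α,9α-isopropylidenedioxy-7β-isopropenyl-4β,5β-dimethyl-10βH-decalin-2-one | C=C(C)[C@H]1C[C@@]2(C)[C@H](CC(=O)C[C@@H]2C)[C@@H]3OC(C)(C)O[C@H]13 | intermediate (not isolated)
19 | 8α,9α-dihydroxy-7β-isopropenyl-4β,5β-dimethyl-10βH-decalin-2-one | C=C(C)[C@H]1C[C@@]2(C)[C@H](CC(=O)C[C@@H]2C)[C@H](O)[C@@H]1O | intermediate
20 | 8α-acetoxy-9α-hydroxy-7β-isopropenyl-4β,5β-dimethyl-10βH-decalin-2-one | C=C(C)[C@H]1C[C@@]2(C)[C@H](CC(=O)C[C@@H]2C)[C@H](O)[C@@H]1OC(C)=O | intermediate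
21 | (4S,5R,7R,8R,9S,10S)-8α-acetoxy-9α-(3-methylbut-2-enoyloxy)-10βH-eremophil-11-en-2-one, i.e. (1S,2R,3R,4aR,5S,8aS)-2-acetoxy-4a,5-dimethyl-7-oxo-3-(prop-1-en-2-yl)decahydronaphthalen-1-yl 3-methylbut-2-enoate | C=C(C)[C@H]1C[C@@]2(C)[C@H](CC(=O)C[C@@H]2C)[C@H](OC(=O)C=C(C)C)[C@@H]1OC(C)=O | target

## Step count and least certain steps

Total: 15 steps. Longest linear sequence: 15 steps (1 and 2 to 21); diene 8 is bought and enters at step 5.

**Step 5 (key step).** The cycloaddition may simply not take place at the fully substituted β-carbon, or the diene may be lost to Lewis-acid-induced polymerisation; ionisation of the allylic acetate or β-elimination in the product, and erosion of endo or facial selectivity, are further risks. Fallback: ring B would be built stepwise from 7, forming the same two bonds in sequence.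
- Conjugate allylation with allyltrimethylsilane/TiCl4 (Hosomi–Sakurai) puts the allyl group on C5 anti to CH3-15. The titanium enolate is trapped in the same flask with acrolein. Axial attack at C10 anti to the then axial CH3-14 should place the new chain cis to the allyl group, giving 5α-allyl-10α-(1-hydroxyallyl)-4β,5β-dimethylcyclohexan-1-one F1.
- Ring-closing metathesis with the second-generation Grubbs catalyst closes C7=C8 to 9β-hydroxy-4β,5β-dimethyl-10βH-decal-7-en-1-one F2.
- The closed aldol transition state of a ring (E)-enolate is expected to give the carbinol epimeric to that of 9. Mitsunobu esterification with acetic acid (PPh3, DIAD) therefore inverts C9 and the route is rejoined at 9.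

**Step 8.** The nucleophile has to enter C7 syn-axial to CH3-14. Opening at C8 through the other half-chair (possibly helped by chelation of the two alkoxides), or no opening at all, are the likely failures.

**Step 12.** Incomplete second lithiation, sulfenylation on nitrogen, or protonation of the vinyllithium before nitrogen loss is complete would give mixtures of alkene and unsulfenylated material. Fallback from 14 by the stepwise enolate version of the transposition:
- LDA at −78 °C (kinetic C2 enolate) and PhSSO2Ph give 8α,9α-isopropylidenedioxy-7β-isopropenyl-4β,5β-dimethyl-2ξ-phenylthio-10βH-decalin-1-one F3.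
- NaBH4 gives the corresponding 1ξ-ol F4.
- MsCl/Et3N gives its 1-O-methanesulfonate F5.
- KOtBu in DMSO removes the sulfur-acidified C2–H to give 8α,9α-isopropylidenedioxy-7β-isopropenyl-4β,5β-dimethyl-2-phenylthio-10βH-decal-1-ene F6.
- F6 is hydrolysed with HgCl2 and then acid exactly as in step 13, rejoining the route at 19 (through 18).

**Step 15 (with step 14).** Acylation of the axial 9-OH is slow, which leaves time for acetyl migration from O8 to O9 followed by acylation of the freed 8-OH, and for deconjugation of the acyl donor. Fallback from 19, reversing the order of ester introduction: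
- Et3SiCl/imidazole at −40 °C silylates the equatorial 8-OH to 9α-hydroxy-7β-isopropenyl-4β,5β-dimethyl-8α-triethylsilyloxy-10βH-decalin-2-one F7.
- 3-Methylbut-2-enoic acid under Steglich conditions (DCC, DMAP) gives its 9-O-(3-methylbut-2-enoate) F8.
- HF·pyridine frees 8α-hydroxy-9α-(3-methylbut-2-enoyloxy)-7β-isopropenyl-4β,5β-dimethyl-10βH-decalin-2-one F9.
- Ac2O/pyridine acetylates the unhindered 8-OH and gives 21.

## Further compounds

F1 | step 5 | 5α-allyl-10α-(1-hydroxyallyl)-4β,5β-dimethylcyclohexan-1-one (carbinol as in F2) | C[C@H]1CCC(=O)[C@H]([C@@H](O)C=C)[C@]1(C)CC=C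
F2 | step 5 | 9β-hydroxy-4β,5β-dimethyl-10βH-decal-7-en-1-one | C[C@H]1CCC(=O)[C@H]2[C@]1(C)CC=C[C@@H]2O
F3 | step 12 | 8α,9α-isopropylidenedioxy-7β-isopropenyl-4β,5β-dimethyl-2ξ-phenylthio-10βH-decalin-1-one | C=C(C)[C@H]1C[C@@]2(C)[C@H](C(=O)C(Sc4ccccc4)C[C@@H]2C)[C@@H]3OC(C)(C)O[C@H]13
F4 | step 12 | 8α,9α-isopropylidenedioxy-7β-isopropenyl-4β,5β-dimethyl-2ξ-phenylthio-10βH-decalin-1ξ-ol | C=C(C)[C@H]1C[C@@]2(C)[C@H](C(O)C(Sc4ccccc4)C[C@@H]2C)[C@@H]3OC(C)(C)O[C@H]13
F5 | step 12 | 1-O-methanesulfonate of F4 | C=C(C)[C@H]1C[C@@]2(C)[C@H](C(OS(C)(=O)=O)C(Sc4ccccc4)C[C@@H]2C)[C@@H]3OC(C)(C)O[C@H]13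
F6 | step 12 | 8α,9α-isopropylidenedioxy-7β-isopropenyl-4β,5β-dimethyl-2-phenylthio-10βH-decal-1-ene | C=C(C)[C@H]1C[C@@]2(C)[C@H](C=C(Sc4ccccc4)C[C@@H]2C)[C@@H]3OC(C)(C)O[C@H]13
F7 | step 15 | 9α-hydroxy-7β-isopropenyl-4β,5β-dimethyl-8α-triethylsilyloxy-10βH-decalin-2-one | C=C(C)[C@H]1C[C@@]2(C)[C@H](CC(=O)C[C@@H]2C)[C@H](O)[C@@H]1O[Si](CC)(CC)CC
F8 | step 15 | 9α-(3-methylbut-2-enoyloxy)-7β-isopropenyl-4β,5β-dimethyl-8α-triethylsilyloxy-10βH-decalin-2-one | C=C(C)[C@H]1C[C@@]2(C)[C@H](CC(=O)C[C@@H]2C)[C@H](OC(=O)C=C(C)C)[C@@H]1O[Si](CC)(CC)CC
F9 | step 15 | 8α-hydroxy-9α-(3-methylbut-2-enoyloxy)-7β-isopropenyl-4β,5β-dimethyl-10βH-decalin-2-one | C=C(C)[C@H]1C[C@@]2(C)[C@H](CC(=O)C[C@@H]2C)[C@H](OC(=O)C=C(C)C)[C@@H]1O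
A1 | alternative 1 | cis-fused 14-oxoeremophila-8,11-diene 2-ethylene ketal | C=C(C)[C@H]1C[C@@]2(C=O)[C@H](CC3(OCCO3)C[C@@H]2C)C=C1
A2 | alternative 2 | cis-fused 9,9-dimethoxy-2-silyloxyeremophila-3,11-dien-8-one | C=C(C)[C@H]1C[C@@]2(C)[C@H](C[C@H](O[Si](C)(C)C(C)(C)C)C=C2C)C(OC)(OC)C1=O
A3 | alternative 3 | cis-fused 4,5-dimethyldecalin-2,9-dione | C1C[C@@]2(C)[C@H](CC(=O)C[C@@H]2C)C(=O)C1
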